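**Plan**
- Retrosynthesis: the two bonds of the dihydropyran ring that tie the pinane to the trione, C3'–C4' (CH2–CH(isobutyl)) and O1'–C2' (ether oxygen–spiro carbon), are cut together (retro-oxa-Diels–Alder) to (−)-β-pinene and an alkylidene trione. The exocyclic C=C of that trione is then cut (retro-Knoevenagel) to syncarpic acid and isovaleraldehyde, and the four C-methyl groups lead back to 2,4,6-trihydroxyacetophenone.
- Enabling feature: in the dihydropyran ring, O1'–C8a'=C4a'–C4' is a vinylogous-ester (1-oxadiene) retron and C3'H2–C2' (quaternary, O-bearing) is the former exocyclic C=CH2 of a 1,1-disubstituted alkene. The mirror-symmetric tetramethyltrione ring makes both carbonyl groups and both alkene geometries of the alkylidene trione equivalent, so only one diene exists.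
- Forward order: the trione ring is made from the aromatic ring (steps 1 and 2), the pinane bicycle is bought intact, and the alkylidene and the dihydropyran ring (the last ring) arise in one flask from three components (step 3).
- Stereochemistry: both bridgehead centres come with (1S,5S)-(−)-β-pinene. The spiro centre and the isobutyl-bearing centre are set together in the cycloaddition by substrate control (addition anti to the gem-dimethyl bridge, C3 methylene of the pinene endo).

Key step: step 3

Assumption: commercial (1S,5S)-(−)-β-pinene of high enantiomeric purity is used, the β-triketones are drawn as enol tautomers, and the bridgehead next to the spiro atom changes its descriptor from S in the pinene to R in the target only through CIP priorities.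

**Step 1**
Reactants: 1 2,4,6-trihydroxyacetophenone
Product: 2 2-acetyl-3-hydroxy-4,4,6,6-tetramethylcyclohex-2-ene-1,5-dione (acetylsyncarpic acid, enol form)
Conditions: NaOMe (5 equiv), MeI (6 equiv), MeOH, 0 °C → reflux; aq HCl work-up
Reagents that add atoms: iodomethane, CI
Why: Exhaustive C-methylation of an acylphloroglucinol (dearomatising phenolate alkylation), in which the soft ring carbons of the phloroglucinolate are alkylated in preference to oxygen, each of the two free positions takes two methyl groups and becomes quaternary, and the acetyl-bearing carbon stays untouched because the product is a delocalised, hindered β-triketone anion; no stereocentre is formed.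

**Step 2**
Reactants: 2 2-acetyl-3-hydroxy-4,4,6,6-tetramethylcyclohex-2-ene-1,5-dione
Product: 3 3-hydroxy-4,4,6,6-tetramethylcyclohex-2-ene-1,5-dione (syncarpic acid, enol form)
Conditions: 6 M aq HCl, reflux
Reagents that add atoms: none
Why: Acid-mediated retro-Claisen C-deacylation of a β-triketone, in which water adds to the exocyclic acetyl carbonyl (the only carbonyl not shielded by a gem-dimethyl group) and C–C cleavage expels the stable enol of the cyclic trione together with acetic acid; no stereocentre is involved.

**Step 3**
Reactants: 3 3-hydroxy-4,4,6,6-tetramethylcyclohex-2-ene-1,5-dione (syncarpic acid); 4 3-methylbutanal (isovaleraldehyde); 5 (1S,5S)-6,6-dimethyl-2-methylidenebicyclo[3.1.1]heptane ((−)-β-pinene)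
Product: 7 the target (1R,2R,4'S,5S)-6,6,6',6',8',8'-hexamethyl-4'-(2-methylpropyl)-3',4'-dihydrospiro[bicyclo[3.1.1]heptane-2,2'-chromene]-5',7'(6'H,8'H)-dione, via 2-(3-methylbutylidene)trione 6 (not isolated)
Conditions: 4 (1.2 equiv), 5 (4 equiv), piperidinium acetate (10 mol %), 4 Å molecular sieves, PhMe, rt → 70 °C
Reagents that add atoms: none
Why: Piperidinium acetate condenses 3 with 4 (Knoevenagel, through a Mannich-type adduct and loss of the amine) to the 2-alkylidene-1,3,5-trione 6, a strongly electron-poor 1-oxa-1,3-diene, which adds to the electron-rich exocyclic alkene of 5 in an inverse-electron-demand oxa-Diels–Alder reaction that is concerted but asynchronous, the CH2 terminus of 5 bonding to the alkylidene carbon ahead of O–C bonding at the tertiary carbon, so that no free 2-pinanyl cation and hence no cyclobutane opening is expected. The closest known reaction type is the domino Knoevenagel/hetero-Diels–Alder reaction of cyclic 1,3-diones, including the thermal cycloaddition of alkylidene β-triketones to terpene alkenes. The 3',4'-dihydro-2H-pyran ring (O1', C2', C3', C4', C4a', C8a') is closed by an intermolecular [4+2] cycloaddition that forms its C3'–C4' and O1'–C2' bonds in the same event, suprafacially on both partners. The spiro centre C2 is controlled by the gem-dimethyl bridge (C6) of 5, whose syn methyl group blocks one face of the exocyclic alkene, so that oxygen is delivered anti to that bridge (2R). C4' is controlled by the endo/exo orientation: with the isobutyl group necessarily outside on the diene, the transition state that places the C3 methylene of the pinene under the trione ring and the bridgehead C1 with its methylene bridge (C7) away from it should be preferred on steric grounds and gives isobutyl cis to C3, that is 4'S. The step needs regio-, face- and endo/exo-selectivity and must outrun the ene reaction and the addition of a second molecule of 3 to 6: the polarisation of the two partners fixes the regiochemistry, the mirror symmetry of the tetramethyltrione ring leaves a single diene, and an excess of 5 in a non-polar buffered medium favours cycloaddition, while the 4'-epimer is the expected minor product and would be removed by chromatography.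

**Compound list**
1 | 2,4,6-trihydroxyacetophenone | CC(=O)c1c(O)cc(O)cc1O | starting material
2 | 2-acetyl-3-hydroxy-4,4,6,6-tetramethylcyclohex-2-ene-1,5-dione (acetylsyncarpic acid) | CC(=O)C1=C(O)C(C)(C)C(=O)C(C)(C)C1=O | intermediate
3 | 3-hydroxy-4,4,6,6-tetramethylcyclohex-2-ene-1,5-dione (syncarpic acid) | CC1(C)C(=O)C=C(O)C(C)(C)C1=O | intermediate
4 | 3-methylbutanal (isovaleraldehyde) | CC(C)CC=O | starting material
5 | (1S,5S)-6,6-dimethyl-2-methylidenebicyclo[3.1.1]heptane ((−)-β-pinene) | C=C1CC[C@H]2C[C@@H]1C2(C)C | starting material
6 | 2,2,4,4-tetramethyl-6-(3-methylbutylidene)cyclohexane-1,3,5-trione | CC(C)CC=C1C(=O)C(C)(C)C(=O)C(C)(C)C1=O | intermediate (not isolated)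
7 | (1R,2R,4'S,5S)-6,6,6',6',8',8'-hexamethyl-4'-(2-methylpropyl)-3',4'-dihydrospiro[bicyclo[3.1.1]heptane-2,2'-chromene]-5',7'(6'H,8'H)-dione | CC(C)C[C@H]1C[C@@]2(CC[C@H]3C[C@@H]2C3(C)C)OC2=C1C(=O)C(C)(C)C(=O)C2(C)C | target

Total step count: 3. Longest linear sequence: 3 steps (1 → 2 → 3 → 7); 4 and 5 are bought and enter in step 3.

**Steps most likely to fail**

Step 3. What may go wrong: weak endo/exo discrimination at the temperature that the in-flask condensation needs, together with loss of the heterodiene to conjugate addition of a second molecule of 3 or to an ene reaction with 5. The fallback sets out from 3 and comes back to the route at 6. Compound 3, 4 and one equivalent of piperidine in CH2Cl2 at 0 °C should give the isolable Mannich base 3-hydroxy-4,4,6,6-tetramethyl-2-[3-methyl-1-(piperidin-1-yl)butyl]cyclohex-2-ene-1,5-dione F1 (racemic at the aminated carbon), which uses up all of 3. Shaking a cold CH2Cl2 solution of F1 with 1 M HCl should remove piperidine and leave 6 in the organic layer. The dried solution is combined with an excess of 5 and kept at 0 °C to room temperature, so that the cycloaddition to 7 runs without heat, amine or free 3.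

Step 1. What may go wrong: competition of O-methylation and stalling at partly methylated stages in the ambident phenolate alkylation. The fallback sets out from 1 and comes back to the route at 2. Double Mannich aminomethylation of 1 (morpholine, aq CH2O, EtOH) at the two free ring positions should give 1-[2,4,6-trihydroxy-3,5-bis(morpholin-4-ylmethyl)phenyl]ethan-1-one F2. Hydrogenolysis (H2, Pd/C, AcOH, 60 °C) should then give 1-(2,4,6-trihydroxy-3,5-dimethylphenyl)ethan-1-one F3. MeI/NaOMe in MeOH then only has to add the two dearomatising methyl groups, at the ring carbons that are already the most nucleophilic, to reach 2.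

Step 2. What may go wrong: retro-Claisen cleavage of the ring at a gem-dimethyl-flanked carbonyl competing with loss of the exocyclic acetyl group, or stalling of the deacylation, in hot acid. The fallback sets out from 2 and comes back to the route at 3. Bromination of 2 at C2 (NBS, NaHCO3, aq THF, 0 °C) should give the non-enolisable 2-acetyl-2-bromo-4,4,6,6-tetramethylcyclohexane-1,3,5-trione F4. Its acetyl group is now lost by hydrolysis at low temperature, giving 2-bromo-3-hydroxy-4,4,6,6-tetramethylcyclohex-2-ene-1,5-dione F5. Zinc dust in AcOH at room temperature should then remove the bromine and give 3.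

**Further compounds**
F1 | step 3 | 3-hydroxy-4,4,6,6-tetramethyl-2-[3-methyl-1-(piperidin-1-yl)butyl]cyclohex-2-ene-1,5-dione (racemic) | CC(C)CC(N1CCCCC1)C1=C(O)C(C)(C)C(=O)C(C)(C)C1=O
F2 | step 1 | 1-[2,4,6-trihydroxy-3,5-bis(morpholin-4-ylmethyl)phenyl]ethan-1-one | CC(=O)c1c(O)c(CN2CCOCC2)c(O)c(CN2CCOCC2)c1O
F3 | step 1 | 1-(2,4,6-trihydroxy-3,5-dimethylphenyl)ethan-1-one | CC(=O)c1c(O)c(C)c(O)c(C)c1O
F4 | step 2 | 2-acetyl-2-bromo-4,4,6,6-tetramethylcyclohexane-1,3,5-trione | CC(=O)C1(Br)C(=O)C(C)(C)C(=O)C(C)(C)C1=O
F5 | step 2 | 2-bromo-3-hydroxy-4,4,6,6-tetramethylcyclohex-2-ene-1,5-dione | CC1(C)C(=O)C(Br)=C(O)C(C)(C)C1=O
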